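**Assumptions:**
- Compounds 6, 7 and 8 are commercial. Compound 8 is also one step from 4-bromo-2-methoxyphenol and BnBr.
- The target's dioxane is the trans-(7R,8R) isomer. I checked this from the SMILES: with C8 = R, C7 = R puts the aryl and CH2OH groups on opposite faces.

## Retrosynthetic overview
1. Silandrin (1) ⇒ anodic dehydrogenative benzylic C–H etherification of seco-polyphenol 2. It goes through a p-quinone methide, and the 4'-OH closes 6-exo. The dioxane ring is formed last, and C7 ends up trans to C8.
2. 2 ⇐ global debenzylation of 3 ⇐ Mitsunobu (inversion) of the 3'-OH of 7,4'-di-O-benzyl-(S)-eriodictyol 4 with the (R)-secondary alcohol 5.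
3. 4 ⇐ (S)-eriodictyol 6, which supplies the intact chromanone ring and the flavanone C2 stereocentre.
4. 5 ⇐ Cu-catalysed opening of (R)-benzyl glycidyl ether 7 by the Grignard reagent of aryl bromide 8. C8 comes from the glycidyl ether.
5. Ring order: the chromanone is already present in 6, and the benzodioxane is closed last.

## Forward route

**Step 1**
Reactants: 7 (R)-benzyl glycidyl ether; 8 1-(benzyloxy)-4-bromo-2-methoxybenzene
Product: 5 (R)-1-(benzyloxy)-3-[4-(benzyloxy)-3-methoxyphenyl]propan-2-ol
Conditions: 8, Mg, THF, reflux, 1 h; then CuI (10 mol %), 7, THF, −20 °C → rt; NH4Cl (aq) workup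
Reagents that add atoms: none
Why: Cu-catalysed Grignard opening of the terminal epoxide carbon (epoxide ring-opening) leaves the C–O stereocentre untouched, so the (R)-configured carbinol is set by 7.

**Step 2**
Reactants: 6 (S)-eriodictyol
Product: 4 7,4'-di-O-benzyl-(S)-eriodictyol (3'-OH and 5-OH free)
Conditions: BnBr (2.1 equiv), K2CO3 (2.1 equiv), DMF, 0 °C → rt, 6 h; chromatographic separation from the tri-O-benzyl and mono-O-benzyl products
Reagents that add atoms: benzyl bromide, BrCc1ccccc1
Why: Williamson etherification follows phenol acidity (7-OH > 4'-OH > 3'-OH), and the chelated 5-OH is inert. This leaves only 3'-OH free, and the mild base and low temperature limit flavanone ring-opening; the C2 stereocentre is untouched.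

**Step 3**
Reactants: 4 7,4'-di-O-benzyl-(S)-eriodictyol; 5 (R)-alcohol
Product: 3 (S)-7,4'-di-O-benzyl-3'-O-[(S)-1-(4-benzyloxy-3-methoxyphenyl)-3-benzyloxypropan-2-yl]eriodictyol
Conditions: PPh3, DIAD, THF, 0 °C → rt, 12 h
Reagents that add atoms: none
Why: Mitsunobu etherification of the 3'-phenol with a secondary alcohol goes by SN2 with clean inversion. The (R)-alcohol therefore becomes the aryl ether with the spatial arrangement required at C8 (R in the target; the descriptor reads S here only because CIP priorities change after ring closure). Regiochemistry is fixed because 3'-OH is the only reactive phenol.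

**Step 4**
Reactants: 3
Product: 2 seco-polyphenol (four benzyl ethers removed; C9-OH, 4'-OH, 4''-OH, 7-OH, 5-OH free)
Conditions: H2 (1 atm), 10 % Pd/C, EtOAc/MeOH 1:1, rt, 3 h
Reagents that add atoms: none
Why: Catalytic hydrogenolysis of aryl and alkyl benzyl ethers is routine. The flavanone C=O and the C2–O bond survive these mild conditions, and no stereocentre is involved.

**Step 5**
Reactants: 2
Product: 1 silandrin
Conditions: undivided cell, RVC anode, Pt cathode, constant current (3 mA), nBu4NBF4 (0.1 M), MeCN/HFIP 3:1, 2,6-lutidine (0.5 equiv), rt, 2.2 F/mol, then aqueous workup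
Reagents that add atoms: none
Why: Proposed new method: anodic dehydrogenative intramolecular benzylic C–H etherification that builds the trans-benzodioxane on an unprotected flavanone polyphenol.
- Mechanism: the 4-alkylguaiacol ring is oxidised by PCET to the phenoxyl radical. A second oxidation and loss of the benzylic proton gives the p-quinone methide, and the cathode reduces H+ to H2. The flavanone ring nearby, held by its 3'-OR substituent, adds its 4'-OH to C7 in a 6-exo-trig oxa-Michael closure.
- Stereochemistry: in HFIP the addition is reversible, so the trans-diequatorial (7R,8R) dioxane is favoured and C7 is set by the pre-existing C8.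
- Closest known reactions: DDQ or anodic generation of p-quinone methides from 4-alkylphenols, and quinone-methide trapping by phenols in biomimetic lignan and flavonolignan synthesis.

## Compound list
1 | silandrin | COc1cc([C@H]2Oc3ccc([C@@H]4CC(=O)c5c(O)cc(O)cc5O4)cc3O[C@@H]2CO)ccc1O | target
2 | (2S)-5,7-dihydroxy-2-{4-hydroxy-3-[(S)-1-(4-hydroxy-3-methoxyphenyl)-3-hydroxypropan-2-yloxy]phenyl}chroman-4-one (seco-polyphenol) | O=C1C[C@@H](c2ccc(O)c(O[C@@H](Cc3ccc(O)c(OC)c3)CO)c2)Oc2cc(O)cc(O)c21 | intermediate
3 | tetra-O-benzyl Mitsunobu ether | O=C1C[C@@H](c2ccc(OCc3ccccc3)c(O[C@@H](Cc3ccc(OCc4ccccc4)c(OC)c3)COCc3ccccc3)c2)Oc2cc(OCc3ccccc3)cc(O)c21 | intermediate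
4 | 7,4'-di-O-benzyl-(S)-eriodictyol | O=C1C[C@@H](c2ccc(OCc3ccccc3)c(O)c2)Oc2cc(OCc3ccccc3)cc(O)c21 | intermediate
5 | (R)-1-(benzyloxy)-3-[4-(benzyloxy)-3-methoxyphenyl]propan-2-ol | COc1cc(C[C@@H](O)COCc2ccccc2)ccc1OCc1ccccc1 | intermediate
6 | (S)-eriodictyol | O=C1C[C@@H](c2ccc(O)c(O)c2)Oc2cc(O)cc(O)c21 | starting material
7 | (R)-benzyl glycidyl ether | c1ccccc1COC[C@H]1CO1 | starting material
8 | 1-(benzyloxy)-4-bromo-2-methoxybenzene | COc1cc(Br)ccc1OCc1ccccc1 | starting material

## Totals
- Total steps: 5
- Longest linear sequence: 4 steps (6 → 4 → 3 → 2 → 1)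

## Three steps most likely to fail
1. **Step 5 (proposed new step).** The B-ring 4'-OH is also oxidisable, which risks oxidation at flavanone C2 and loss of the C2 stereocentre, and the product can be over-oxidised.
   - Fallback (known chemistry): oxidise 2 with DDQ (1.1 equiv) in wet dioxane to the p-hydroxybenzylic alcohol. This is a C7 epimer mixture, which does not matter because the quinone methide re-forms. Then close with Sc(OTf)3 or aqueous HCl/THF, which equilibrates to the thermodynamic trans-benzodioxane.
2. **Step 2 (7,4'-selective dibenzylation).** Selectivity over the tri-O-benzyl and mono-O-benzyl products, and partial racemisation under base, may give poor yield or ee.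
   - Fallback: use the intrinsic 4'-OH nucleophilicity instead of protecting it. React 7-O-benzyl-eriodictyol with the cyclic sulfate of (1S,2S)-3-benzyloxy-1-(4-benzyloxy-3-methoxyphenyl)propane-1,2-diol. The 4'-O attacks the benzylic C7 first and the 3'-O then closes at C8, both with inversion. The diol comes from (S)-2,3-O-isopropylideneglyceraldehyde plus the aryl Grignard, with the diastereomer separated.
3. **Step 3 (Mitsunobu).** The 3'-phenol is hindered and weakly acidic, so elimination to the styrene or basic ring-opening of the flavanone may compete.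
   - Fallback: convert 5 to its 2-nitrobenzenesulfonate and displace it with the 3'-phenoxide of 4 (Cs2CO3, DMF, 40 °C). This is an SN2 with inversion through a different mechanism.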